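## Retrosynthetic overview
1. The target comes from a boron-mediated Knoevenagel (Pabon) condensation of aryl aldehyde **15** with feruloylacetone **18**.
2. Aldehyde **15** comes from TEMPO oxidation of the benzylic alcohol in **14**. Alcohol **14** comes from catalyst-controlled reduction of cyclohexenone **13**.
3. The only ring is formed in one pot: an organocatalytic Michael addition of aryloxyacetaldehyde **12** to enone **8**, then intramolecular aldol condensation. This sets C-5 and the aryloxy carbon C-4 (C-4 is trans to C-5).
4. Enone **8** comes from cross-metathesis of dienone **6** with ethyl vinyl ketone. Dienone **6** comes from (S)-3-methylpent-4-enal **3**, made by organocatalytic conjugate vinylation of crotonaldehyde, which is the first stereocentre.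

**Assumption:** Catalyst enantiomers are assigned by analogy to model systems: (2R,5R)-imidazolidinone in step 1, (S)-diarylprolinol silyl ether in step 7 and (R)-Me-CBS in step 8. The curcumin unit is drawn as the enol tautomer, as in the target SMILES.

## Route

**Step 1**
Reactants: **1** crotonaldehyde; **2** potassium vinyltrifluoroborate
Product: **3** (S)-3-methylpent-4-enal
Conditions: (2R,5R)-5-benzyl-2-tert-butyl-3-methylimidazolidin-4-one·TFA (20 mol%), CH2Cl2/iPrOH, 0 °C → rt
Reagents that add atoms: potassium vinyltrifluoroborate, C=C[B-](F)(F)F.[K+] (reactant **2**)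
Why: Iminium-ion organocatalytic conjugate addition of a vinyl trifluoroborate to an enal. The benzyl group shields the Re face of the E-iminium, so vinyl adds to the Si face and sets the methyl-bearing stereocentre (S), the first stereocentre.

**Step 2**
Reactants: **3**; **4** 2-methylprop-1-enylmagnesium bromide
Product: **5** (6S)-2,6-dimethylocta-2,7-dien-4-ol (mixture of carbinol epimers)
Conditions: THF, −78 → 0 °C; then aq. NH4Cl
Reagents that add atoms: 2-methylprop-1-enylmagnesium bromide, CC(C)=C[Mg]Br (reactant **4**)
Why: Grignard 1,2-addition to the aldehyde. The carbinol epimers do not matter because the next step oxidises that carbon, and the β-stereocentre cannot epimerise.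

**Step 3**
Reactants: **5**
Product: **6** (S)-2,6-dimethylocta-2,7-dien-4-one
Conditions: activated MnO2 (10 equiv), CH2Cl2, rt
Reagents that add atoms: none
Why: MnO2 oxidises the allylic alcohol chemoselectively to the dienone and leaves the terminal alkene untouched.

**Step 4**
Reactants: **6**; **7** ethyl vinyl ketone (pent-1-en-3-one)
Product: **8** (S,E)-2,6-dimethylundeca-2,7-diene-4,9-dione
Conditions: Hoveyda–Grubbs II (5 mol%), CH2Cl2, 40 °C
Reagents that add atoms: ethyl vinyl ketone, C=CC(=O)CC (reactant **7**)
Why: Cross-metathesis of the monosubstituted alkene with a vinyl ketone gives the E-enone. The hindered β,β-dimethyl enone is inert, and the stereocentre is not touched. Ethylene is lost.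

**Step 5**
Reactants: **9** vanillyl alcohol; **10** allyl bromide
Product: **11** 4-(allyloxy)-3-methoxybenzyl alcohol
Conditions: K2CO3, acetone, reflux
Reagents that add atoms: allyl bromide, C=CCBr (reactant **10**)
Why: Williamson alkylation is selective for the phenol over the benzylic alcohol.

**Step 6**
Reactants: **11**
Product: **12** 2-[4-(hydroxymethyl)-2-methoxyphenoxy]acetaldehyde
Conditions: OsO4 (2 mol%), NaIO4 (4 equiv), 2,6-lutidine, dioxane/H2O 3:1, rt; use crude
Reagents that add atoms: sodium periodate, [Na+].[O-]I(=O)(=O)=O (stoichiometric oxygen source; the OsO4 is catalytic and adds nothing); water, O (co-solvent, hydrolyses the osmate ester)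
Why: Lemieux–Johnson oxidative cleavage of the terminal alkene of the allyl ether (net alkene + 2 [O] → ArOCH2CHO + CH2O) gives the aryloxyacetaldehyde without touching the benzylic alcohol or the arene.

**Step 7**
Reactants: **12** (1.5 equiv); **8**
Product: **13** (4R,5R)-4-[4-(hydroxymethyl)-2-methoxyphenoxy]-2-methyl-5-[(2S)-6-methyl-4-oxohept-5-en-2-yl]cyclohex-2-en-1-one
Conditions: (S)-α,α-diphenylprolinol TMS ether (20 mol%), PhCO2H (20 mol%), toluene, 4 °C, 48 h; then pyrrolidine/AcOH (30 mol% each), 40 °C (one pot)
Reagents that add atoms: none beyond the reactants (H2O is lost in the condensation)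
Why: Proposed new method: enamine Michael addition of an α-aryloxyacetaldehyde to a β-alkyl acyclic ethyl enone, followed by 6-(enolendo)-exo-trig aldol condensation of the resulting 1,5-ketoaldehyde, a Robinson-type annulation that builds the whole ring in one pot. Mechanism: the (S)-catalyst forms the E-enamine and shields one face, and the enone approaches the open face in a synclinal arrangement. By analogy with syn-selective additions to nitroalkenes, this gives the (R) configuration at the new β-carbon (ring C-5, bearing the side chain). The existing (S) side-chain stereocentre is assumed to be matched with this bias. The α-aryloxy carbon is epimerisable via enamine/enol, so C-4 funnels to the trans-diequatorial (4R) isomer relative to C-5. The aldol closes onto the ethyl ketone, whose CH2 is the only α-position that gives a six-membered ring; closure through the side-chain ketone would give a cyclopentane and is the main risk. The closest known reactions are organocatalytic Michael additions of α-alkoxyaldehydes to enones or nitroolefins, and organocatalytic Robinson annulations.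

**Step 8**
Reactants: **13**
Product: **14** (1S,4R,5R)-4-[4-(hydroxymethyl)-2-methoxyphenoxy]-2-methyl-5-[(2S)-6-methyl-4-oxohept-5-en-2-yl]cyclohex-2-en-1-ol
Conditions: (R)-Me-CBS (20 mol%), catecholborane (3 equiv), toluene, −78 → −40 °C; then aq. NaHCO3
Reagents that add atoms: none
Why: Corey–Bakshi–Shibata reduction. The catalyst controls the facial delivery of hydride, giving the (1S)-allylic alcohol cis to the aryloxy group, as in the target. The extra borane equivalents cover the benzylic OH, and the hindered β,β-dimethyl dienone reacts more slowly than the ring enone.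

**Step 9**
Reactants: **14**
Product: **15** 4-{[(1R,4S,6R)-4-hydroxy-3-methyl-6-[(2S)-6-methyl-4-oxohept-5-en-2-yl]cyclohex-2-en-1-yl]oxy}-3-methoxybenzaldehyde
Conditions: TEMPO (10 mol%), PhI(OAc)2 (1.1 equiv), CH2Cl2, 0 °C
Reagents that add atoms: none
Why: TEMPO/PIDA oxidation is selective for the unhindered primary benzylic alcohol over the hindered secondary allylic alcohol, and no stereocentre is affected.

**Step 10**
Reactants: **16** vanillin; **17** acetylacetone (4 equiv)
Product: **18** feruloylacetone, (E)-6-(4-hydroxy-3-methoxyphenyl)hex-5-ene-2,4-dione
Conditions: B2O3, B(OBu)3, n-BuNH2 (cat.), EtOAc, 50 °C; then 1 M HCl, 60 °C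
Reagents that add atoms: acetylacetone, CC(=O)CC(C)=O (reactant **17**)
Why: Pabon boron-chelate Knoevenagel condensation. The boron chelate protects the central carbon, and excess acetylacetone favours mono-condensation.

**Step 11**
Reactants: **15**; **18** (1.5 equiv)
Product: **19** Bisabolocurcumin ether
Conditions: **18** premixed with B2O3 and B(OBu)3, EtOAc, 40 °C; add **15** and n-BuNH2 (20 mol%), 40–50 °C; then NaOAc/AcOH aq. buffer, 40 °C
Reagents that add atoms: none beyond the reactants (H2O is lost)
Why: Pabon condensation of the terminal methyl of the boron chelate with the aryl aldehyde gives the E-enone, and the diketone is drawn as its enol. The mild buffered workup avoids ionising the allylic aryl ether.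

## Compound list
1 | crotonaldehyde | C/C=C/C=O | starting material
2 | potassium vinyltrifluoroborate | C=C[B-](F)(F)F.[K+] | starting material
3 | (S)-3-methylpent-4-enal | C=C[C@@H](C)CC=O | intermediate
4 | 2-methylprop-1-enylmagnesium bromide | CC(C)=C[Mg]Br | starting material
5 | (6S)-2,6-dimethylocta-2,7-dien-4-ol (epimeric at C-4) | C=C[C@@H](C)CC(O)C=C(C)C | intermediate
6 | (S)-2,6-dimethylocta-2,7-dien-4-one | C=C[C@@H](C)CC(=O)C=C(C)C | intermediate
7 | ethyl vinyl ketone | C=CC(=O)CC | starting material
8 | (S,E)-2,6-dimethylundeca-2,7-diene-4,9-dione | CCC(=O)/C=C/[C@@H](C)CC(=O)C=C(C)C | intermediate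
9 | vanillyl alcohol | COc1cc(CO)ccc1O | starting material
10 | allyl bromide | C=CCBr | starting material
11 | 4-(allyloxy)-3-methoxybenzyl alcohol | C=CCOc1ccc(CO)cc1OC | intermediate
12 | 2-[4-(hydroxymethyl)-2-methoxyphenoxy]acetaldehyde | O=CCOc1ccc(CO)cc1OC | intermediate
13 | (4R,5R)-4-aryloxy-2-methyl-5-[(2S)-6-methyl-4-oxohept-5-en-2-yl]cyclohex-2-en-1-one | OCc1ccc(O[C@H]2C=C(C)C(=O)C[C@@H]2[C@@H](C)CC(=O)C=C(C)C)c(OC)c1 | intermediate
14 | (1S,4R,5R)-cyclohexenol | OCc1ccc(O[C@H]2C=C(C)[C@@H](O)C[C@@H]2[C@@H](C)CC(=O)C=C(C)C)c(OC)c1 | intermediate
15 | aryl aldehyde ether (1R,4S,6R ring) | O=Cc1ccc(O[C@H]2C=C(C)[C@@H](O)C[C@@H]2[C@@H](C)CC(=O)C=C(C)C)c(OC)c1 | intermediate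
16 | vanillin | COc1cc(C=O)ccc1O | starting material
17 | acetylacetone | CC(=O)CC(C)=O | starting material
18 | feruloylacetone | COc1cc(/C=C/C(=O)CC(C)=O)ccc1O | intermediate
19 | Bisabolocurcumin ether | COc1cc(/C=C/C(=O)/C=C(O)/C=C/c2ccc(O[C@H]3C=C(C)[C@@H](O)C[C@@H]3[C@@H](C)CC(=O)C=C(C)C)c(OC)c2)ccc1O | target

## Totals
Total steps: 11. Longest linear sequence: 8 (steps 1, 2, 3, 4, 7, 8, 9, 11).

## Three steps most likely to fail
1. **Step 7 (proposed new annulation).** β-Alkyl acyclic enones are poor enamine acceptors, the aldol could close onto the side-chain ketone to give a cyclopentane, and the catalyst and substrate stereocontrol could be mismatched.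
   - Fallback: use Enders SAMP-hydrazone chemistry instead. Make the SAMP hydrazone of the TBS-protected **12**, add its azaenolate to **8**, cleave the hydrazone, then close the ring by aldol condensation with pyrrolidine/AcOH.
2. **Step 8 (CBS reduction).** Diastereoselectivity or chemoselectivity may be poor because the side-chain dienone and free benzylic OH are present.
   - Fallback: Luche reduction (NaBH4/CeCl3·7H2O, −78 °C) of **13**, separation of the epimers, and Mitsunobu inversion of the trans isomer (p-nitrobenzoic acid, DIAD, PPh3; then K2CO3/MeOH).
3. **Step 11 (Pabon condensation on a sensitive substrate).** The allylic aryl ether, the free secondary alcohol and the multiple enones may not survive, or the yield may be low.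
   - Fallback: convert **15** to the enal with Ph3P=CHCHO. Perform an aldol with the lithium enolate of TBS-protected dehydrozingerone (LiHMDS, −78 °C), oxidise the β-hydroxyketone with DMP to the 1,3-diketone, and remove the TBS group with TBAF/AcOH. The ring alcohol would be protected as its TES ether throughout.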